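**Retrosynthetic overview**
- The endgame removes the C6 acetate, the C3 ketal and the Mitsunobu ether bond O–C11. This leads back to a drim-7-ene-6α,11-diol (C3 protected) and umbelliferone.
- C11, H-9, the C7=C8 alkene and the C6 oxygen are all developed from a C9 enone in ring B. The sequence is dienyl triflate, CO insertion, alpha-face epoxidation of C6=C7, and SmI2 opening.
- Ring A of the trans-decalin is cut at C1–C10 and C3–C4. The C1–C2–C3 unit is acrylonitrile and the remainder is 6-methylcarvone, made from (R)-carvone.
- Enabling feature: in ring A the fully substituted carbons C10 and C4 sit 1,3 across C5 and are spanned by C1H2–C2H2–C3(=O). C10 is alpha to the C9 carbonyl of ring B, so it reacts as an enolate carbon. C4 is the internal carbon of the isopropenyl group on C5, so it becomes a tertiary radical after hydrogen atom transfer. These two sites match the CH2 terminus and the nitrile carbon of acrylonitrile.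
- Ring order: ring B comes from the chiral pool and carries C5. Ring A is closed in step 2. The coumarin is attached late.

Key step: step 2

Remark: drimane numbering is used throughout, also for the monocycles (carvone C1 = C9, C2 = C8, C3 = C7, C4 = C6, C5 = C5, C6 = C10, C8 = C4); alpha is the face of H-5.

Step 1
Reactants: 1 (R)-(−)-carvone
Product: 2 6-methylcarvone, both C10 epimers
Conditions: LiN(i-Pr)2, THF, −78 °C; MeI, −78 to 0 °C
Reagents that add atoms: iodomethane CI
Why: Kinetic alpha-prime deprotonation of the cross-conjugated enone and SN2 enolate alkylation install the future C10 methyl group, and the new stereocenter needs no control because it is flattened again in step 2.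

Step 2
Reactants: 2 6-methylcarvone; 3 acrylonitrile
Product: 6 trans-fused 11-nordrim-7-ene-3,9-dione, via cyanoethyl ketone 4 (not isolated), via ring A ketimine 5 (not isolated)
Conditions: 3 (1.0 equiv, slow addition), KOt-Bu (10 mol %), t-BuOH–THF, −10 °C; AcOH (10 mol %) as soon as 2 is consumed; then EtOH, Fe(acac)3 (30 mol %), PhSiH3, 60 °C, high dilution; then 1 M aq HCl, rt
Reagents that add atoms: water O
Why: Base-catalysed Michael addition (cyanoethylation) of the enolate carbon C10 to the CH2 terminus of 3 forms C1–C10, and the protic medium protonates the alpha-cyano carbanion before it can add to the enone carbon C7. After neutralisation the iron hydride formed from Fe(acac)3 and PhSiH3 transfers a hydrogen atom to the CH2 terminus of the isopropenyl group, which creates the second C4 methyl group and the tertiary C4 radical. This radical closes ring A by 6-exo-dig attack on the nitrile carbon (C3–C4), the iminyl radical is reduced to ketimine 5 and acid hydrolysis gives the C3 ketone; the closest known reaction types are the cyanoethylation of alpha-branched ketones and the iron-catalysed reductive alkene–nitrile cyclisation to hindered ketones. The only new stereocenter, C10, is set by attack of 3 on the planar enolate from the face opposite to the C5 isopropenyl group, so both epimers of 2 converge on one quaternary configuration and the trans-diequatorial C1 and C4 arms enforce the trans ring fusion. Chemoselectivity rests on faster hydrogen atom transfer to the electron-rich 1,1-disubstituted alkene than to the hindered trisubstituted enone, on the absence of any other acceptor that the C4 radical can reach through a five- or six-membered transition state, and on the single equivalent of 3, which leaves no free acceptor for an intermolecular Giese addition.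

Step 3
Reactants: 6 11-nordrim-7-ene-3,9-dione
Product: 7 3,3-ethylenedioxy-11-nordrim-7-en-9-one
Conditions: HOCH2CH2OH, p-TsOH (cat.), benzene, reflux, Dean–Stark trap
Reagents that add atoms: ethylene glycol OCCO
Why: Acid-catalysed ketalisation should select the saturated C3 ketone because the C9 carbonyl is conjugated and flanked by the quaternary C10 and the C8 methyl group.

Step 4
Reactants: 7 3,3-ethylenedioxy-11-nordrim-7-en-9-one
Product: 8 3,3-ethylenedioxy-11-nordrima-6,8-dien-9-yl triflate
Conditions: KN(SiMe3)2, THF, −78 to 0 °C; PhNTf2, 0 °C to rt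
Reagents that add atoms: N-phenylbis(trifluoromethanesulfonimide) O=S(=O)(N(c1ccccc1)S(=O)(=O)C(F)(F)F)C(F)(F)F
Why: With C10 quaternary the enone can only be deprotonated at the gamma carbon C6, and O-sulfonylation of the extended dienolate (enol triflate formation) places a coupling handle on the hindered C9.

Step 5
Reactants: 8 dienyl triflate
Product: 9 methyl 3,3-ethylenedioxydrima-6,8-dien-11-oate
Conditions: CO (1 atm), Pd(OAc)2 (5 mol %), PPh3, Et3N, MeOH–DMF, 60 °C
Reagents that add atoms: carbon monoxide [C-]#[O+]; methanol CO
Why: Palladium-catalysed methoxycarbonylation of the vinyl triflate brings in C11 through oxidative addition to zerovalent palladium and CO insertion, which avoids any nucleophilic addition to the hindered C9 carbonyl.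

Step 6
Reactants: 9 dienoate
Product: 10 methyl 6α,7α-epoxy-3,3-ethylenedioxydrim-8-en-11-oate
Conditions: mCPBA, Na2HPO4, CH2Cl2, 0 °C
Reagents that add atoms: 3-chloroperoxybenzoic acid O=C(OO)c1cccc(Cl)c1
Why: Prilezhaev epoxidation should take the electron-richer gamma,delta alkene C6=C7 of the dienoate, and the beta methyl groups on C10 and C4 block the beta face so that oxygen arrives from the alpha face and fixes C6.

Step 7
Reactants: 10 epoxy enoate
Product: 11 methyl 3,3-ethylenedioxy-6α-hydroxydrim-7-en-11-oate (9α-H)
Conditions: SmI2, THF–MeOH, −78 °C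
Reagents that add atoms: none
Why: Two-electron reduction of the gamma,delta-epoxy enoate by SmI2 (vinylogous reductive epoxide opening) cleaves the allylic C7–O bond with retention at C6, and kinetic alpha protonation of the samarium dienolate from the open alpha face should set H-9 alpha and leave the C7=C8 alkene.

Step 8
Reactants: 11 hydroxy ester
Product: 12 3,3-ethylenedioxydrim-7-ene-6α,11-diol
Conditions: LiAlH4, THF, 0 °C
Reagents that add atoms: none
Why: Hydride reduction of the ester should give the primary C11 alcohol faster than the beta,gamma-unsaturated ester can enolise, and the ketal is inert.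

Step 9
Reactants: 12 diol; 13 umbelliferone (7-hydroxycoumarin)
Product: 14 7-[(3,3-ethylenedioxy-6α-hydroxydrim-7-en-11-yl)oxy]coumarin
Conditions: PPh3, DIAD, toluene, 0 °C to rt
Reagents that add atoms: none
Why: The Mitsunobu etherification should activate the primary C11 hydroxyl in preference to the secondary C6 hydroxyl shielded by the C4 methyl groups, and the acidic phenol 13 displaces the oxyphosphonium group at a carbon that is not a stereocenter.

Step 10
Reactants: 14 hydroxy ether
Product: 15 7-[(6α-acetoxy-3,3-ethylenedioxydrim-7-en-11-yl)oxy]coumarin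
Conditions: Ac2O, pyridine, DMAP (cat.), CH2Cl2, rt
Reagents that add atoms: acetic anhydride CC(=O)OC(C)=O
Why: DMAP-catalysed acylation esterifies the only free hydroxyl group with retention at C6.

Step 11
Reactants: 15 acetoxy ketal
Product: 16 target, (5R,6S,9S,10R)-6-acetoxy-11-(2-oxo-2H-chromen-7-yloxy)drim-7-en-3-one
Conditions: 1 M aq HCl, THF, rt
Reagents that add atoms: water O
Why: Mild acid-catalysed ketal hydrolysis, helped by relief of strain next to the gem-dimethyl carbon C4, should free the C3 ketone while the acetate, the aryl ether and the coumarin lactone persist.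

**Compound list**
1 | (R)-(−)-carvone, (5R)-2-methyl-5-(prop-1-en-2-yl)cyclohex-2-en-1-one | C1C=C(C)C(=O)C[C@@H]1C(C)=C | starting material
2 | 6-methylcarvone, (5R)-2,6-dimethyl-5-(prop-1-en-2-yl)cyclohex-2-en-1-one, both epimers at the methyl-bearing carbon | C1C=C(C)C(=O)C(C)[C@@H]1C(C)=C | intermediate
3 | acrylonitrile | C=CC#N | starting material
4 | 6-(2-cyanoethyl)-6-methylcarvone, cyanoethyl trans and methyl cis to the isopropenyl group | C1C=C(C)C(=O)[C@@](C)(CCC#N)[C@@H]1C(C)=C | intermediate
5 | 3-imino-11-nordrim-7-en-9-one (N–H ketimine, 5α-H, 10β-methyl) | C1C=C(C)C(=O)[C@@]2(C)CCC(=N)C(C)(C)[C@H]12 | intermediate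
6 | 11-nordrim-7-ene-3,9-dione, (4aS,8aS)-2,5,5,8a-tetramethyl-4a,5,8,8a-tetrahydronaphthalene-1,6(4H,7H)-dione | C1C=C(C)C(=O)[C@@]2(C)CCC(=O)C(C)(C)[C@H]12 | intermediate
7 | 3,3-ethylenedioxy-11-nordrim-7-en-9-one | C1C=C(C)C(=O)[C@@]2(C)CCC3(OCCO3)C(C)(C)[C@H]12 | intermediate
8 | 3,3-ethylenedioxy-11-nordrima-6,8-dien-9-yl trifluoromethanesulfonate | C1=CC(C)=C(OS(=O)(=O)C(F)(F)F)[C@@]2(C)CCC3(OCCO3)C(C)(C)[C@H]12 | intermediate
9 | methyl 3,3-ethylenedioxydrima-6,8-dien-11-oate | C1=CC(C)=C(C(=O)OC)[C@@]2(C)CCC3(OCCO3)C(C)(C)[C@H]12 | intermediate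
10 | methyl 6α,7α-epoxy-3,3-ethylenedioxydrim-8-en-11-oate | O1[C@H]2[C@@H]1C(C)=C(C(=O)OC)[C@@]3(C)CCC4(OCCO4)C(C)(C)[C@H]23 | intermediate
11 | methyl 3,3-ethylenedioxy-6α-hydroxydrim-7-en-11-oate (9α-H) | O[C@H]1C=C(C)[C@H](C(=O)OC)[C@@]2(C)CCC3(OCCO3)C(C)(C)[C@H]12 | intermediate
12 | 3,3-ethylenedioxydrim-7-ene-6α,11-diol | O[C@H]1C=C(C)[C@H](CO)[C@@]2(C)CCC3(OCCO3)C(C)(C)[C@H]12 | intermediate
13 | umbelliferone (7-hydroxycoumarin) | Oc1ccc2ccc(=O)oc2c1 | starting material
14 | 7-[(3,3-ethylenedioxy-6α-hydroxydrim-7-en-11-yl)oxy]coumarin | O[C@H]1C=C(C)[C@H](COc2ccc3ccc(=O)oc3c2)[C@@]2(C)CCC3(OCCO3)C(C)(C)[C@H]12 | intermediate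
15 | 7-[(6α-acetoxy-3,3-ethylenedioxydrim-7-en-11-yl)oxy]coumarin | CC(=O)O[C@H]1C=C(C)[C@H](COc2ccc3ccc(=O)oc3c2)[C@@]2(C)CCC3(OCCO3)C(C)(C)[C@H]12 | intermediate
16 | 6α-acetoxy-3-oxodrim-7-en-11-yl umbelliferyl ether (CNP0140705.1) | CC(=O)O[C@H]1C=C(C)[C@H](COc2ccc3ccc(=O)oc3c2)[C@@]2(C)CCC(=O)C(C)(C)[C@H]12 | target

Total step count: 11. Longest linear sequence: 11 steps, from 1.

**Steps most likely to fail**

**Step 2.** Three processes could erode the annulation:
- The alpha-cyano carbanion may add a second time, intramolecularly, to C7 and build a bicyclo[2.2.2]octane.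
- Attack may occur through the extended dienolate at C8.
- The C4 radical may be quenched by hydrogen transfer before the slow nitrile closure.

The fallback sets out from 2 and comes back at 6, forming the two bonds one after the other.
- The kinetic enolate of 2 (LiN(i-Pr)2, THF, −78 °C) would be allylated with allyl bromide, anti to the isopropenyl group, to give 6-allyl-6-methylcarvone F1.
- Disiamylborane and then NaBO3 would hydroborate only the monosubstituted alkene to give the primary alcohol F2.
- Dess–Martin oxidation would give the aldehyde F3.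
- The Fe(acac)3/PhSiH3 reductive alkene–carbonyl radical cyclisation would close ring A to the C3 carbinol F4.
- A second Dess–Martin oxidation returns to 6.

**Step 7.** Regiocontrol or facial selectivity at C9 would be lost if the samarium dienolate is protonated at C7 or from the beta face. The alkene could also drift into conjugation with the ester.

The fallback sets out from 7 and comes back at 12, building C6–O and C11 in the opposite order.
- TBSOTf/Et3N would give the silyl dienol ether F5.
- mCPBA would oxidise its gamma carbon from the alpha face (vinylogous Rubottom oxidation) to the 6α-hydroxy enone F6.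
- Wittig methylenation with excess Ph3P=CH2 (from Ph3PCH3Br and KOt-Bu, toluene, heat) would give the hydroxy diene F7.
- 9-BBN and then NaBO3 would hydroborate the exocyclic C9=C11 terminus from the alpha face to give 12.

**Step 9.** The two hydroxyl groups may be poorly discriminated. Displacement at the neopentyl-like C11 may be sluggish, and allylic substitution or elimination at C6 could compete.

The fallback sets out from 11 and comes back at 14, differentiating the oxygens by protection.
- TESCl/imidazole would give the silyl ether ester F8.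
- LiAlH4 would give the mono-protected alcohol F9.
- The Mitsunobu reaction with 13 would give the silyl ether coumarin F10.
- TBAF would remove the silyl group to give 14.

**Further compounds**
F1 | step 2 | 6-allyl-6-methylcarvone, allyl trans to isopropenyl | C1C=C(C)C(=O)[C@@](C)(CC=C)[C@@H]1C(C)=C
F2 | step 2 | 6-(3-hydroxypropyl)-6-methylcarvone | C1C=C(C)C(=O)[C@@](C)(CCCO)[C@@H]1C(C)=C
F3 | step 2 | 6-(3-oxopropyl)-6-methylcarvone | C1C=C(C)C(=O)[C@@](C)(CCC=O)[C@@H]1C(C)=C
F4 | step 2 | 3-hydroxy-11-nordrim-7-en-9-one, C3 epimers | C1C=C(C)C(=O)[C@@]2(C)CCC(O)C(C)(C)[C@H]12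
F5 | step 7 | 9-(tert-butyldimethylsilyloxy)-3,3-ethylenedioxy-11-nordrima-6,8-diene | C1=CC(C)=C(O[Si](C)(C)C(C)(C)C)[C@@]2(C)CCC3(OCCO3)C(C)(C)[C@H]12
F6 | step 7 | 3,3-ethylenedioxy-6α-hydroxy-11-nordrim-7-en-9-one | O[C@H]1C=C(C)C(=O)[C@@]2(C)CCC3(OCCO3)C(C)(C)[C@H]12
F7 | step 7 | 3,3-ethylenedioxydrima-7,9(11)-dien-6α-ol | O[C@H]1C=C(C)C(=C)[C@@]2(C)CCC3(OCCO3)C(C)(C)[C@H]12
F8 | step 9 | methyl 3,3-ethylenedioxy-6α-(triethylsilyloxy)drim-7-en-11-oate | CC[Si](CC)(CC)O[C@H]1C=C(C)[C@H](C(=O)OC)[C@@]2(C)CCC3(OCCO3)C(C)(C)[C@H]12
F9 | step 9 | 3,3-ethylenedioxy-6α-(triethylsilyloxy)drim-7-en-11-ol | CC[Si](CC)(CC)O[C@H]1C=C(C)[C@H](CO)[C@@]2(C)CCC3(OCCO3)C(C)(C)[C@H]12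
F10 | step 9 | 7-{[3,3-ethylenedioxy-6α-(triethylsilyloxy)drim-7-en-11-yl]oxy}coumarin | CC[Si](CC)(CC)O[C@H]1C=C(C)[C@H](COc2ccc3ccc(=O)oc3c2)[C@@]2(C)CCC3(OCCO3)C(C)(C)[C@H]12
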